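**Retrosynthetic overview**

1. The route rests on ring A (C3a–C4–C5–C6–C7–C7a). Its hydroxyls at C4 and C6, one carbon apart on a ring fused to the furan, mark it as the aromatic enol of a cyclic 1,3-dione spanning C4–C5–C6 between furan carbon C3a and the C7 methine. It is therefore opened at C5–C6.
2. That bond comes from an intramolecular Claisen condensation: the 3-acetyl group of a 2,3,5-trisubstituted furan attacks the methyl ester of the C2 side chain, which already carries the 1,1-dimethylallyl group on the future C7.
3. The C2–C1′ bond to ring B is made just before, by Suzuki coupling of 5-bromofuran 19 with ring-B boronate 7.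
4. The furan comes from dimethyl 3-oxoglutarate and chloroacetaldehyde (Feist–Benary). An Ireland–Claisen rearrangement of the prenyl ester sets the reverse prenyl group, and the furoate is turned into the acetyl group through its Weinreb amide. Ring B comes from 3-bromo-5-methoxyphenol by directed metalation and prenylation.
5. Ring order: furan (step 4), ring B brought in intact (step 10), ring A last (step 11), then desilylation.

Key step: step 11

Remark on the chemistry: the ring-B phenol is carried as its triisopropylsilyl ether instead of a tert-butyldimethylsilyl ether. The bulkier group shields both of its ortho positions in the metalation of step 2 and resists the alkoxide of step 11 better. The stereocentre made in step 7 is racemic and is erased when ring A aromatises, so no stereocontrol is needed. Compounds 1, 3, 8 and 9 (50% aqueous solution) are taken as catalogue chemicals.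

**Route**

Step 1
Reactants: 1 3-bromo-5-methoxyphenol
Product: 2 (3-bromo-5-methoxyphenoxy)triisopropylsilane
Conditions: iPr3SiCl, imidazole, DMF, rt
Reagents that add atoms: chlorotriisopropylsilane, CC(C)[Si](Cl)(C(C)C)C(C)C
Why: Silylation of a phenol with a silyl chloride and imidazole is routine, and the bulky silyl ether is inert to the organolithium steps that follow.

Step 2
Reactants: 2 (3-bromo-5-methoxyphenoxy)triisopropylsilane; 3 prenyl bromide (1-bromo-3-methylbut-2-ene)
Product: 5 1-bromo-3-methoxy-2-(3-methylbut-2-en-1-yl)-5-(triisopropylsilyloxy)benzene, via aryllithium 4 (not isolated)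
Conditions: LiN(iPr)2, THF, −78 °C; then CuBr·SMe2 (0.2 equiv), 3, −78 → −20 °C
Reagents that add atoms: none
Why: Directed ortho-lithiation should remove the proton flanked by bromine and the coordinating methoxy group, since the other two ring positions are shielded by the non-coordinating silyl ether; copper-mediated SN2-type allylation at the unsubstituted terminus of prenyl bromide then follows at a temperature that keeps lithium bromide from being lost.

Step 3
Reactants: 5 1-bromo-3-methoxy-2-(3-methylbut-2-en-1-yl)-5-(triisopropylsilyloxy)benzene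
Product: 7 2-[3-methoxy-2-(3-methylbut-2-en-1-yl)-5-(triisopropylsilyloxy)phenyl]-4,4,5,5-tetramethyl-1,3,2-dioxaborolane, via aryllithium 6 (not isolated)
Conditions: n-BuLi, THF, −78 °C; then iPrOBpin, −78 °C → rt
Reagents that add atoms: 2-isopropoxy-4,4,5,5-tetramethyl-1,3,2-dioxaborolane, CC(C)OB1OC(C)(C)C(C)(C)O1
Why: Bromine–lithium exchange is faster than any deprotonation at −78 °C, and trapping the aryllithium with the isopropoxy borate is the standard route to a pinacol boronate.

Step 4
Reactants: 8 dimethyl 3-oxoglutarate; 9 chloroacetaldehyde (50% in water)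
Product: 10 methyl 2-(2-methoxy-2-oxoethyl)furan-3-carboxylate
Conditions: pyridine, 50 °C
Reagents that add atoms: none
Why: Feist–Benary furan synthesis: aldol addition of one active methylene to the aldehyde, O-alkylation of the enol by the chloromethyl carbon and dehydration give the furan, with the second methylene left as the C2 acetate arm.

Step 5
Reactants: 10 methyl 2-(2-methoxy-2-oxoethyl)furan-3-carboxylate
Product: 11 2-[3-(methoxycarbonyl)furan-2-yl]acetic acid
Conditions: LiOH·H2O (1.0 equiv), THF/H2O, 0 °C; then 1 M HCl
Reagents that add atoms: lithium hydroxide, [Li+].[OH-]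
Why: Selective saponification: the non-conjugated acetate ester is far more electrophilic than the furan-3-carboxylate, which is a vinylogous carbonate, so one equivalent of hydroxide in the cold should cleave only the side-chain ester.

Step 6
Reactants: 11 2-[3-(methoxycarbonyl)furan-2-yl]acetic acid; 3 prenyl bromide
Product: 12 3-methylbut-2-en-1-yl 2-[3-(methoxycarbonyl)furan-2-yl]acetate
Conditions: KHCO3, DMF, rt
Reagents that add atoms: none
Why: O-alkylation of a carboxylate with an allylic bromide; the weak base is chosen so that the acidic methylene is not C-alkylated.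

Step 7
Reactants: 12 3-methylbut-2-en-1-yl 2-[3-(methoxycarbonyl)furan-2-yl]acetate
Product: 16 methyl 2-[3-(methoxycarbonyl)furan-2-yl]-3,3-dimethylpent-4-enoate (racemic), via silyl ketene acetal 13 (not isolated), via trimethylsilyl ester 14 (not isolated), via carboxylic acid 15 (not isolated)
Conditions: LiN(SiMe3)2, Me3SiCl, THF, −78 → 50 °C; aqueous work-up; then Me3SiCHN2, toluene/MeOH, 0 °C
Reagents that add atoms: chlorotrimethylsilane, C[Si](C)(C)Cl (atoms stay only in 13 and 14); (trimethylsilyl)diazomethane, C[Si](C)(C)C=[N+]=[N-]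
Why: Ireland–Claisen rearrangement: the silyl ketene acetal of the prenyl ester undergoes a [3,3] shift that bonds the α-carbon to the dimethyl-substituted allyl terminus and so gives the 1,1-dimethylallyl group; the new stereocentre is racemic and is erased in step 11; the crude acid is methylated on oxygen, which its steric hindrance does not impede.

Step 8
Reactants: 16 methyl 2-[3-(methoxycarbonyl)furan-2-yl]-3,3-dimethylpent-4-enoate
Product: 18 methyl 2-(3-acetylfuran-2-yl)-3,3-dimethylpent-4-enoate (racemic), via Weinreb amide 17 (not isolated)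
Conditions: MeNHOMe·HCl (1.5 equiv), iPrMgCl (3.0 equiv), THF, −20 °C; then MeMgBr, −20 → 0 °C; aq. NH4Cl
Reagents that add atoms: N,O-dimethylhydroxylamine hydrochloride, CNOC.Cl (atoms stay only in 17); methylmagnesium bromide, C[Mg]Br
Why: Weinreb ketone synthesis: the magnesium amide should convert only the unhindered furoate, because the other ester sits beside a tertiary carbon that bears a quaternary carbon; the chelated tetrahedral adduct of the amide with MeMgBr releases the methyl ketone only on quench, so there is no over-addition and no early condensation.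

Step 9
Reactants: 18 methyl 2-(3-acetylfuran-2-yl)-3,3-dimethylpent-4-enoate
Product: 19 methyl 2-(3-acetyl-5-bromofuran-2-yl)-3,3-dimethylpent-4-enoate (racemic)
Conditions: NBS, DMF, 0 °C → rt, dark
Reagents that add atoms: N-bromosuccinimide, O=C1CCC(=O)N1Br
Why: Electrophilic aromatic bromination goes to the only free α-position of the furan (C5), which is activated by the ring oxygen and not conjugated with the acetyl group; the hindered terminal alkene and the ketone are much less reactive under ionic, acid-free conditions.

Step 10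
Reactants: 19 methyl 2-(3-acetyl-5-bromofuran-2-yl)-3,3-dimethylpent-4-enoate; 7 2-[3-methoxy-2-(3-methylbut-2-en-1-yl)-5-(triisopropylsilyloxy)phenyl]-4,4,5,5-tetramethyl-1,3,2-dioxaborolane
Product: 20 methyl 2-{3-acetyl-5-[3-methoxy-2-(3-methylbut-2-en-1-yl)-5-(triisopropylsilyloxy)phenyl]furan-2-yl}-3,3-dimethylpent-4-enoate (racemic)
Conditions: Pd(OAc)2, SPhos, K3PO4, toluene/H2O, 70 °C
Reagents that add atoms: none
Why: Suzuki–Miyaura coupling of an electron-poor 2-bromofuran with an ortho-substituted arylboronate is well served by a biarylphosphine ligand, and the phosphate base is too weak to enolise the methyl ketone and start the condensation.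

Step 11
Reactants: 20 methyl 2-{3-acetyl-5-[3-methoxy-2-(3-methylbut-2-en-1-yl)-5-(triisopropylsilyloxy)phenyl]furan-2-yl}-3,3-dimethylpent-4-enoate
Product: 22 2-[3-methoxy-2-(3-methylbut-2-en-1-yl)-5-(triisopropylsilyloxy)phenyl]-7-(2-methylbut-3-en-2-yl)-1-benzofuran-4,6-diol, via cyclic 1,3-dione 21 (not isolated)
Conditions: KOtBu (3 equiv), tBuOH/THF, degassed, 0 → 50 °C, high dilution; AcOH quench
Reagents that add atoms: none
Why: tert-Butoxide deprotonates reversibly, so although the more acidic C7–H gives an unreactive extended enolate as the resting state, proton exchange through tert-butanol keeps supplying the acetyl enolate, whose carbon (the future C5) adds to the ester carbonyl (C6) and expels methoxide to give dione 21. Dione 21 then loses its C5 and C7 protons to become the aromatic 4,6-diol, which is held as its phenoxide, and this makes the condensation irreversible. The closest known reaction type is the intramolecular Claisen (Dieckmann-type) condensation of ortho-acetyl arylacetates to 1,3-dihydroxyarenes. Ring A closes in a 6-(enolexo)-exo-trig mode, with the furan C2 and C3 substituents held cis on a rigid ring so that nucleophile and electrophile are within reach. No stereocentre is formed and the racemic C7 centre disappears on aromatisation. The step needs attack on the hindered ester to beat intermolecular condensation and the aryl silyl ether to survive, which the six-membered intramolecular geometry, dilution, the aromatisation driving force and a bulky, poorly nucleophilic alkoxide should secure; no regiochemical choice exists because O1 is already bonded to C7a and the quaternary group already sits on C7.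

Step 12
Reactants: 22 2-[3-methoxy-2-(3-methylbut-2-en-1-yl)-5-(triisopropylsilyloxy)phenyl]-7-(2-methylbut-3-en-2-yl)-1-benzofuran-4,6-diol
Product: 23 2-[5-hydroxy-3-methoxy-2-(3-methylbut-2-en-1-yl)phenyl]-7-(2-methylbut-3-en-2-yl)-1-benzofuran-4,6-diol (target)
Conditions: Bu4NF, AcOH, THF, 0 °C
Reagents that add atoms: none
Why: Fluoride-mediated desilylation of an aryl silyl ether; the acetic acid buffer keeps the electron-rich triphenol and its acid- and base-sensitive allyl groups close to neutral.

**Compound list**

1 | 3-bromo-5-methoxyphenol | COc1cc(O)cc(Br)c1 | starting material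
2 | (3-bromo-5-methoxyphenoxy)triisopropylsilane | COc1cc(Br)cc(O[Si](C(C)C)(C(C)C)C(C)C)c1 | intermediate
3 | prenyl bromide (1-bromo-3-methylbut-2-ene) | CC(C)=CCBr | starting material
4 | [2-bromo-6-methoxy-4-(triisopropylsilyloxy)phenyl]lithium | COc1cc(O[Si](C(C)C)(C(C)C)C(C)C)cc(Br)c1[Li] | intermediate
5 | 1-bromo-3-methoxy-2-(3-methylbut-2-en-1-yl)-5-(triisopropylsilyloxy)benzene | COc1cc(O[Si](C(C)C)(C(C)C)C(C)C)cc(Br)c1CC=C(C)C | intermediate
6 | [3-methoxy-2-(3-methylbut-2-en-1-yl)-5-(triisopropylsilyloxy)phenyl]lithium | COc1cc(O[Si](C(C)C)(C(C)C)C(C)C)cc([Li])c1CC=C(C)C | intermediate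
7 | 2-[3-methoxy-2-(3-methylbut-2-en-1-yl)-5-(triisopropylsilyloxy)phenyl]-4,4,5,5-tetramethyl-1,3,2-dioxaborolane | COc1cc(O[Si](C(C)C)(C(C)C)C(C)C)cc(B2OC(C)(C)C(C)(C)O2)c1CC=C(C)C | intermediate
8 | dimethyl 3-oxoglutarate | COC(=O)CC(=O)CC(=O)OC | starting material
9 | chloroacetaldehyde | O=CCCl | starting material
10 | methyl 2-(2-methoxy-2-oxoethyl)furan-3-carboxylate | COC(=O)Cc1occc1C(=O)OC | intermediate
11 | 2-[3-(methoxycarbonyl)furan-2-yl]acetic acid | COC(=O)c1ccoc1CC(=O)O | intermediate
12 | 3-methylbut-2-en-1-yl 2-[3-(methoxycarbonyl)furan-2-yl]acetate | COC(=O)c1ccoc1CC(=O)OCC=C(C)C | intermediate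
13 | methyl 2-{2-[(3-methylbut-2-en-1-yl)oxy]-2-(trimethylsilyloxy)ethenyl}furan-3-carboxylate (silyl ketene acetal, double-bond geometry not controlled) | COC(=O)c1ccoc1C=C(O[Si](C)(C)C)OCC=C(C)C | intermediate
14 | trimethylsilyl 2-[3-(methoxycarbonyl)furan-2-yl]-3,3-dimethylpent-4-enoate (racemic) | C=CC(C)(C)C(C(=O)O[Si](C)(C)C)c1occc1C(=O)OC | intermediate
15 | 2-[3-(methoxycarbonyl)furan-2-yl]-3,3-dimethylpent-4-enoic acid (racemic) | C=CC(C)(C)C(C(=O)O)c1occc1C(=O)OC | intermediate
16 | methyl 2-[3-(methoxycarbonyl)furan-2-yl]-3,3-dimethylpent-4-enoate (racemic) | C=CC(C)(C)C(C(=O)OC)c1occc1C(=O)OC | intermediate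
17 | methyl 2-{3-[methoxy(methyl)carbamoyl]furan-2-yl}-3,3-dimethylpent-4-enoate (racemic) | C=CC(C)(C)C(C(=O)OC)c1occc1C(=O)N(C)OC | intermediate
18 | methyl 2-(3-acetylfuran-2-yl)-3,3-dimethylpent-4-enoate (racemic) | C=CC(C)(C)C(C(=O)OC)c1occc1C(C)=O | intermediate
19 | methyl 2-(3-acetyl-5-bromofuran-2-yl)-3,3-dimethylpent-4-enoate (racemic) | C=CC(C)(C)C(C(=O)OC)c1oc(Br)cc1C(C)=O | intermediate
20 | methyl 2-{3-acetyl-5-[3-methoxy-2-(3-methylbut-2-en-1-yl)-5-(triisopropylsilyloxy)phenyl]furan-2-yl}-3,3-dimethylpent-4-enoate (racemic; key-step precursor) | C=CC(C)(C)C(C(=O)OC)c1oc(-c2cc(O[Si](C(C)C)(C(C)C)C(C)C)cc(OC)c2CC=C(C)C)cc1C(C)=O | intermediate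
21 | 2-[3-methoxy-2-(3-methylbut-2-en-1-yl)-5-(triisopropylsilyloxy)phenyl]-7-(2-methylbut-3-en-2-yl)-5,7-dihydro-1-benzofuran-4,6-dione (racemic) | C=CC(C)(C)C1C(=O)CC(=O)c2cc(-c3cc(O[Si](C(C)C)(C(C)C)C(C)C)cc(OC)c3CC=C(C)C)oc12 | intermediate
22 | 2-[3-methoxy-2-(3-methylbut-2-en-1-yl)-5-(triisopropylsilyloxy)phenyl]-7-(2-methylbut-3-en-2-yl)-1-benzofuran-4,6-diol (key-step product) | C=CC(C)(C)c1c(O)cc(O)c2cc(-c3cc(O[Si](C(C)C)(C(C)C)C(C)C)cc(OC)c3CC=C(C)C)oc12 | intermediate
23 | 2-[5-hydroxy-3-methoxy-2-(3-methylbut-2-en-1-yl)phenyl]-7-(2-methylbut-3-en-2-yl)-1-benzofuran-4,6-diol | C=CC(C)(C)c1c(O)cc(O)c2cc(-c3cc(O)cc(OC)c3CC=C(C)C)oc12 | target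

**Step count**

Total: 12 steps. Longest linear sequence: 9 steps (steps 4–12, from dimethyl 3-oxoglutarate). The ring-B branch is 3 steps (steps 1–3) and joins at step 10.

**Steps most likely to fail, with fallbacks**

Step 11 (key step). The substrate may rest as the C7 ester enolate, and the ketone enolate may then attack the hindered ester too slowly, so that intermolecular condensation or loss of the silyl ether takes over. The fallback closes the same C5–C6 bond by a pericyclic path that uses the acidity of C7–H instead of fighting it. It sets out from 20. SN2 demethylation of the ester (LiI, pyridine, reflux) should give the keto acid F1. tert-Butyldimethylsilyl triflate and triethylamine should then give the silyl ester that also carries the silyl enol ether of the acetyl group, F2. Oxalyl chloride with catalytic DMF converts the silyl ester under neutral conditions into the acid chloride F3. Triethylamine in toluene at 80 °C removes hydrogen chloride to give the furyl(tert-alkyl)ketene F4 (not isolated). Its dienylketene unit C5=C4–C3a=C7a–C7=C6=O should undergo 6π electrocyclisation and tautomerise to the 4-silyloxy-6-hydroxybenzofuran F5. The fluoride conditions of step 12, with enough Bu4NF for both silyl ethers, bring the material back to the route at target 23.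

Step 8. The two methyl esters may not be told apart cleanly: amide formation at the furoate, which is a vinylogous carbonate next to a bulky C2 substituent, may be slow enough for enolisation of, or attack on, the side-chain ester to compete. The fallback protects the side chain as its carboxylate. It sets out from acid 15, isolated after the aqueous work-up of step 7 instead of being esterified. MeNHOMe·HCl and excess iPrMgCl act on the magnesium carboxylate to give the Weinreb amide acid F6. MeMgBr then gives the keto acid F7. O-Methylation with (trimethylsilyl)diazomethane returns to the route at 18.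

Step 2. The ortho-lithiated aryl bromide may lose lithium bromide to an aryne before allylation is complete, and the copper-mediated allylation may give some attack at the dimethyl-substituted terminus of prenyl bromide. The fallback separates the metalation from the C–C bond formation. It sets out from 2. The aryllithium is quenched at −78 °C with iodine to give (3-bromo-4-iodo-5-methoxyphenoxy)triisopropylsilane F8. A palladium-catalysed Suzuki–Miyaura coupling of the C–I bond with prenylboronic acid pinacol ester, using a bulky biarylphosphine chosen for coupling at the unsubstituted allyl terminus, returns to the route at 5 with the C–Br bond intact.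

**Further compounds**

F1 | step 11 | 2-{3-acetyl-5-[3-methoxy-2-(3-methylbut-2-en-1-yl)-5-(triisopropylsilyloxy)phenyl]furan-2-yl}-3,3-dimethylpent-4-enoic acid (racemic) | C=CC(C)(C)C(C(=O)O)c1oc(-c2cc(O[Si](C(C)C)(C(C)C)C(C)C)cc(OC)c2CC=C(C)C)cc1C(C)=O
F2 | step 11 | tert-butyldimethylsilyl 2-{3-[1-(tert-butyldimethylsilyloxy)ethenyl]-5-[3-methoxy-2-(3-methylbut-2-en-1-yl)-5-(triisopropylsilyloxy)phenyl]furan-2-yl}-3,3-dimethylpent-4-enoate (racemic) | C=CC(C)(C)C(C(=O)O[Si](C)(C)C(C)(C)C)c1oc(-c2cc(O[Si](C(C)C)(C(C)C)C(C)C)cc(OC)c2CC=C(C)C)cc1C(=C)O[Si](C)(C)C(C)(C)C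
F3 | step 11 | 2-{3-[1-(tert-butyldimethylsilyloxy)ethenyl]-5-[3-methoxy-2-(3-methylbut-2-en-1-yl)-5-(triisopropylsilyloxy)phenyl]furan-2-yl}-3,3-dimethylpent-4-enoyl chloride (racemic) | C=CC(C)(C)C(C(=O)Cl)c1oc(-c2cc(O[Si](C(C)C)(C(C)C)C(C)C)cc(OC)c2CC=C(C)C)cc1C(=C)O[Si](C)(C)C(C)(C)C
F4 | step 11 | 2-{3-[1-(tert-butyldimethylsilyloxy)ethenyl]-5-[3-methoxy-2-(3-methylbut-2-en-1-yl)-5-(triisopropylsilyloxy)phenyl]furan-2-yl}-3,3-dimethylpenta-1,4-dien-1-one (ketene) | C=CC(C)(C)C(=C=O)c1oc(-c2cc(O[Si](C(C)C)(C(C)C)C(C)C)cc(OC)c2CC=C(C)C)cc1C(=C)O[Si](C)(C)C(C)(C)C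
F5 | step 11 | 4-(tert-butyldimethylsilyloxy)-2-[3-methoxy-2-(3-methylbut-2-en-1-yl)-5-(triisopropylsilyloxy)phenyl]-7-(2-methylbut-3-en-2-yl)-1-benzofuran-6-ol | C=CC(C)(C)c1c(O)cc(O[Si](C)(C)C(C)(C)C)c2cc(-c3cc(O[Si](C(C)C)(C(C)C)C(C)C)cc(OC)c3CC=C(C)C)oc12
F6 | step 8 | 2-{3-[methoxy(methyl)carbamoyl]furan-2-yl}-3,3-dimethylpent-4-enoic acid (racemic) | C=CC(C)(C)C(C(=O)O)c1occc1C(=O)N(C)OC
F7 | step 8 | 2-(3-acetylfuran-2-yl)-3,3-dimethylpent-4-enoic acid (racemic) | C=CC(C)(C)C(C(=O)O)c1occc1C(C)=O
F8 | step 2 | (3-bromo-4-iodo-5-methoxyphenoxy)triisopropylsilane | COc1cc(O[Si](C(C)C)(C(C)C)C(C)C)cc(Br)c1I
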